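## The problem

Compound 24 is a coumarin. Benzene ring A (C4a, C5, C6, C7, C8, C8a) is fused to lactone ring B (O1, C2, C3, C4), and C3 is joined by an sp2–sp2 bond to C2′ of a 6′-methyl-dihydropyran-4-one, ring C (O1′, C2′=C3′, C4′=O, C5′H2, C6′H–CH3). Ring A bears no hydrogen: C5 carries the (S)-2-hydroxypropyl chain, C6 and C8 carry methyl groups, C7 a hydroxyl and C8a the lactone oxygen, so six different groups must be placed in a fixed order around one ring. The two stereocentres, the side-chain carbinol (S) and C6′ (R), lie on opposite sides of the flat coumarin core. Neither can direct the other, so each must be brought in enantiopure and then left untouched. Ring C is a β-alkoxy enone: a base that deprotonates C5′ can expel O1′ from C6′, and re-addition would scramble C6′. The lactone opens with hydroxide or alkoxide, and the resorcinol-type ring A is easily oxidised. A free 2-arylethanol beside an activated, unsubstituted ring position would trap a one-carbon electrophile as an isochroman under acid, so the carbinol must be masked while C4 is attached. The feature the plan uses is that, once ring B is removed, C4a is the only carbon of ring A that bears hydrogen, it is ortho to the C8a hydroxyl and para to the C7 hydroxyl, and only the C8a hydroxyl is next to it. An electrophile carrying C4, C3, the ester carbon C2 and ring C can therefore bond at one site only and lactonise in one way only.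

## Retrosynthesis

**24 to 23.** The O–Si bond of the side-chain carbinol is cut. A triisopropylsilyl ether is chosen because it keeps the carbinol oxygen out of the acid-mediated ring closure and comes off with buffered fluoride. An ester would need base or acidic methanolysis in the presence of ring C, and a benzyl ether would need hydrogenolysis in the presence of two enone-type double bonds. The forward step must only avoid basic fluoride.

**23 to 11 and 21.** The C4–C4a bond and the O1–C2 bond are cut, which removes ring B and divides the molecule into the resorcinol 11 and the enamino ester 21, each carrying one stereocentre. Three neighbouring cuts were weighed: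
- Cutting C3–C4 (Knoevenagel closure) needs a separate formylation at C4a and an amine base, which ring C tolerates poorly.
- Cutting C2–C3 needs a styrene that already contains the C4–C4a bond.
- Cutting C3–C2′ needs a metalated ring C, which would not survive.

The chosen cut uses the nucleophilicity that C4a already has. The forward reaction must form the carbon–carbon bond at C4a, lose dimethylamine and lactonise, all under acid, without freeing the carbinol.

**21 to 20.** The C3=C4 double bond is cut. C4 comes from an amide acetal and C3 is the methylene of the ester 20. The forward condensation must take place at this methylene, which is activated by the ester and, through C2′=C3′, by the ketone, and not at C5′.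

**20 to 17, then to 14 and 15.** Ring C is opened at O1′–C2′ (cyclodehydration of a δ-hydroxy β-diketone), and the chain 17 is cut at C3′–C4′ into the amide 14 and the dianion 16 of methyl acetoacetate 15. A hetero-Diels–Alder construction of ring C would need an asymmetric catalyst to set C6′. Here C6′ is bought with 12, and its C–O bond is never broken. The forward steps need a γ-selective acylation that stops at the ketone and a ring closure that can only give the six-membered ring.

**14 to 13 to 12.** The amide C–N bond and the O–Si bond are cut. The N-methoxy-N-methyl amide is the acyl donor that does not over-add, and the silyl ether protects the hydroxyl against the bases of the next two steps and falls off in the acid that closes ring C.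

**11 to 10, 8 and 6.** The two O–CH2 bonds of the methoxymethyl ethers and the two ring–methyl bonds (C8–CH3, then C6–CH3) are cut. Methoxymethyl ethers are chosen over methyl ethers because they direct both lithiations strongly and leave under mild Lewis acid with the silyl ether intact. Methyl ethers would save step 1 but need a boron trihalide at the end, which would strip the silyl group and endanger the homobenzylic carbinol. The C8 position lies between both oxygens and is metalated first. The two ring hydrogens that remain in 8 are equivalent, so the second methylation has one possible outcome.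

**6 to 5, then to 2 and 3, then to 1.** The silyl ether is cut, then the C5–CH2 bond, which leads back to the aryl Grignard reagent 4 from bromide 2 and to (S)-propylene oxide 3. Bromide 2 comes from 5-bromoresorcinol 1. The stereocentre is bought, the epoxide is opened at its unsubstituted carbon, and the mirror symmetry of 2 removes any regiochemical question.

## Roads not taken

**Alternative 1:** Ring A would be built by cutting C5–C6 and C4a–C8a. Heating the bis-silyloxy diene A1 with the ynoate A2 would give a cycloadduct that loses methanol to form the resorcylate A3.
- Merits: all six substituents of ring A are placed in one step by the polarisation of the two partners, no aryl metalation is needed, and C4 is already attached to C4a as the ester carbon.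
- Weak points: A1 is substituted at its reacting terminus and at C8, and A2 is a β-alkyl ynoate; both features slow the cycloaddition and give the sensitive diene time to decompose. A3 holds C4 at the ester oxidation level, so it must be reduced to the aldehyde in the presence of two phenols before ring B can be closed at C3–C4 by Knoevenagel condensation with 20, under the amine base that ring C tolerates least. A2 and A1 each need their own short synthesis, so the total is no shorter than thirteen steps.
- Comparison: this road is better in that it avoids two low-temperature lithiations and the protection and deprotection of the phenols. The chosen plan sets against this a commercial aromatic core, metalations that each have one possible site, and a closure of ring B that forms both bonds in acid without passing through the aldehyde.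

**Alternative 2:** Ring A would be built by cutting C8–C8a, C6–C7 and C4a–C8a. Heating the cyclobutenone A4 with the silyloxyalkyne A5 would give, by electrocyclic opening to a vinylketene, ketene–alkyne cycloaddition, a second opening and 6π closure, the phenol A6 with C8a–OH free and C7–O silylated.
- Merits: one thermal, neutral step gives the pentasubstituted ring with its two oxygens differentiated and C4a left as C–H, so A6 could enter the same acid-mediated closure of ring B; a silylated C7 oxygen would also make the ring less prone to oxidation than 11.
- Weak points: A4 has to be assembled over several steps by ketene cycloaddition to a chiral alkyne and dehalogenation, with a regiochemical question of its own, and A5 is moisture-sensitive and made by ester homologation. The differentiation of the oxygens buys nothing here, because only the C8a hydroxyl is ortho to C4a in any case.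
- Comparison: this road reaches the stage of 11 by a longer route and leaves the closure of ring B unsolved. The chosen plan reaches 11 in six standard operations from 1.

**Alternative 3:** Ring B would be closed by cutting C2–C3 and O1–C2, with carbon monoxide as C2. Pd(OAc)2 under carbon monoxide, with benzoquinone to reoxidise zerovalent palladium to divalent palladium, would convert the 2-hydroxystyryl dihydropyranone A7 into the bis-silyl coumarin A8.
- Merits: the medium is neither acidic nor basic, so both silyl ethers and ring C are safe, and the lactone carbonyl is introduced without an ester.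
- Weak points: A7 already contains the C4–C4a bond and the C3–C2′ link, so the resorcinol must first be formylated and olefinated with a ring C reagent, and the convergence of the chosen plan is lost. The C3–H bond to be functionalised belongs to an electron-poor cross-conjugated dienone, C3′–H competes, 2-vinylphenols can cyclise oxidatively to benzofurans under divalent palladium, and benzoquinone may oxidise the electron-rich phenol.
- Comparison: this road is gentler on the protecting groups than hot acid. The chosen plan sets against this fewer steps and a ring closure known for activated phenols, with the silyl ether as its one exposed point.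

Key step: step 12

Assumption: 21 is drawn as its E isomer and 22 as its Z isomer; both double bonds equilibrate under the acid of step 12, so the geometry assigned does not affect the outcome, and 19 is a mixture of epimers at its hemiketal carbon that converge on dehydration.

## Route

Step 1
Reactants: 1 5-bromobenzene-1,3-diol (5-bromoresorcinol)
Product: 2 1-bromo-3,5-bis(methoxymethoxy)benzene
Conditions: MOMCl, i-Pr2NEt, CH2Cl2, 0 °C → rt
Reagents that add atoms: chloromethyl methyl ether, COCCl
Why: O-alkylation of both phenols by the α-chloro ether (Williamson-type acetal formation); the methoxymethyl groups later direct both lithiations and can be removed without touching a silyl ether.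

Step 2
Reactants: 2 1-bromo-3,5-bis(methoxymethoxy)benzene; 3 (S)-propylene oxide
Product: 5 (S)-1-[3,5-bis(methoxymethoxy)phenyl]propan-2-ol, via arylmagnesium bromide 4 (not isolated)
Conditions: Mg, THF, 45 °C; then CuI (10 mol %), 3, −30 → 0 °C; aq. NH4Cl
Reagents that add atoms: none
Why: Grignard formation followed by copper-catalysed SN2 opening of the epoxide at its unsubstituted carbon; the stereocentre of 3 takes no part and appears unchanged as the S carbinol, and CuI suppresses bromohydrin formation.

Step 3
Reactants: 5 (S)-1-[3,5-bis(methoxymethoxy)phenyl]propan-2-ol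
Product: 6 {[(S)-1-[3,5-bis(methoxymethoxy)phenyl]propan-2-yl]oxy}triisopropylsilane
Conditions: TIPSOTf, 2,6-lutidine, CH2Cl2, −78 → 0 °C
Reagents that add atoms: triisopropylsilyl trifluoromethanesulfonate, CC(C)[Si](OS(=O)(=O)C(F)(F)F)(C(C)C)C(C)C
Why: Silylation of a secondary alcohol with a silyl triflate and a hindered pyridine base; at low temperature the alcohol reacts far faster than the aryl acetals are activated.

Step 4
Reactants: 6 {[(S)-1-[3,5-bis(methoxymethoxy)phenyl]propan-2-yl]oxy}triisopropylsilane
Product: 8 {[(S)-1-[3,5-bis(methoxymethoxy)-4-methylphenyl]propan-2-yl]oxy}triisopropylsilane, via 4-lithio arene 7 (not isolated)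
Conditions: n-BuLi, THF, 0 °C; then MeI, 0 °C → rt
Reagents that add atoms: iodomethane, CI
Why: Directed ortho-metalation; the ring hydrogen between the two methoxymethoxy groups is the most acidic and is chelated from both sides, and the aryllithium is methylated by SN2 on iodomethane to install the future C8 methyl.

Step 5
Reactants: 8 {[(S)-1-[3,5-bis(methoxymethoxy)-4-methylphenyl]propan-2-yl]oxy}triisopropylsilane
Product: 10 {[(S)-1-[3,5-bis(methoxymethoxy)-2,4-dimethylphenyl]propan-2-yl]oxy}triisopropylsilane, via 2-lithio arene 9 (not isolated)
Conditions: s-BuLi, TMEDA, THF, −78 °C; then MeI, −78 °C → rt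
Reagents that add atoms: iodomethane, CI
Why: Second directed ortho-metalation; the two remaining ring hydrogens are equivalent and each is ortho to one methoxymethoxy group, so only one monomethyl product is possible, and ring lithiation beside the acetal oxygen should outrun benzylic deprotonation because alkoxy groups direct lateral metalation poorly.

Step 6
Reactants: 10 {[(S)-1-[3,5-bis(methoxymethoxy)-2,4-dimethylphenyl]propan-2-yl]oxy}triisopropylsilane
Product: 11 2,4-dimethyl-5-[(S)-2-(triisopropylsilyloxy)propyl]benzene-1,3-diol
Conditions: ZnBr2, n-PrSH, CH2Cl2, 0 °C → rt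
Reagents that add atoms: none
Why: Lewis acid-mediated cleavage of aryl acetals with thiol capture; ZnBr2 activates the methoxymethyl ethers and the thiol intercepts the methoxymethyl cation before it can alkylate the free ring position, while the much less labile secondary silyl ether should stay in place.

Step 7
Reactants: 12 methyl (R)-3-hydroxybutanoate
Product: 13 methyl (R)-3-(tert-butyldimethylsilyloxy)butanoate
Conditions: TBSCl, imidazole, DMF, rt
Reagents that add atoms: tert-butyldimethylsilyl chloride, CC(C)(C)[Si](C)(C)Cl
Why: Standard silylation of a secondary alcohol; it protects the hydroxyl from the organometallic bases of steps 8 and 9 and does not touch the stereocentre.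

Step 8
Reactants: 13 methyl (R)-3-(tert-butyldimethylsilyloxy)butanoate
Product: 14 (R)-3-(tert-butyldimethylsilyloxy)-N-methoxy-N-methylbutanamide
Conditions: MeNHOMe·HCl, i-PrMgCl, THF, −20 → 0 °C
Reagents that add atoms: N,O-dimethylhydroxylamine hydrochloride, CNOC.Cl
Why: Aminolysis of the ester by the magnesium amide of N,O-dimethylhydroxylamine (Weinreb amide formation); the stereocentre is β to the carbonyl and is not affected.

Step 9
Reactants: 14 (R)-3-(tert-butyldimethylsilyloxy)-N-methoxy-N-methylbutanamide; 15 methyl acetoacetate
Product: 17 methyl (R)-7-(tert-butyldimethylsilyloxy)-3,5-dioxooctanoate, via acetoacetate dianion 16 (not isolated)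
Conditions: 15 (2.2 equiv), NaH, THF, 0 °C; n-BuLi, 0 °C; then 14, −78 → 0 °C; aq. HCl
Reagents that add atoms: none
Why: Claisen-type C-acylation of the acetoacetate dianion at its terminal carbon; the chelated tetrahedral adduct of the N-methoxy-N-methyl amide persists until work-up, so the new ketone is not attacked again, and the excess dianion absorbs the acidic proton of the product.

Step 10
Reactants: 17 methyl (R)-7-(tert-butyldimethylsilyloxy)-3,5-dioxooctanoate
Product: 20 methyl 2-[(R)-6-methyl-4-oxo-5,6-dihydro-4H-pyran-2-yl]acetate, via hydroxy diketo ester 18 (not isolated), via cyclic hemiketal 19 (not isolated)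
Conditions: 48% aq. HF, MeCN, 0 °C → rt; then TsOH·H2O (cat.), PhMe, rt
Reagents that add atoms: none
Why: Acidic desilylation frees the hydroxyl, which adds to the C3 ketone to give the six-membered hemiketal (the only ring size within reach), and acid-catalysed dehydration gives the vinylogous ester (cyclodehydration of a δ-hydroxy β-diketone); the C–O bond at C6′ is never broken, so the R configuration of 12 is kept.

Step 11
Reactants: 20 methyl 2-[(R)-6-methyl-4-oxo-5,6-dihydro-4H-pyran-2-yl]acetate
Product: 21 methyl (E)-3-(dimethylamino)-2-[(R)-6-methyl-4-oxo-5,6-dihydro-4H-pyran-2-yl]acrylate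
Conditions: Me2NCH(OMe)2, PhMe, 60 °C
Reagents that add atoms: N,N-dimethylformamide dimethyl acetal, COC(OC)N(C)C
Why: Condensation of an amide acetal with an active methylene compound; the exocyclic CH2 is activated by the ester and, through C2′=C3′, by the ketone, so it should react well below the temperature at which the simple α-methylene C5′ does, and the near-neutral medium does not open ring C.

Step 12
Reactants: 11 2,4-dimethyl-5-[(S)-2-(triisopropylsilyloxy)propyl]benzene-1,3-diol; 21 methyl (E)-3-(dimethylamino)-2-[(R)-6-methyl-4-oxo-5,6-dihydro-4H-pyran-2-yl]acrylate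
Product: 23 7-hydroxy-6,8-dimethyl-3-[(R)-6-methyl-4-oxo-5,6-dihydro-4H-pyran-2-yl]-5-[(S)-2-(triisopropylsilyloxy)propyl]-2H-chromen-2-one, via 2-hydroxycinnamate ester 22 (not isolated)
Conditions: anhydrous AcOH, CF3CO2H (2 equiv), 70 °C, Ar
Reagents that add atoms: none
Why: Acid protonates the vinylogous amide 21 at the ring C carbonyl oxygen, which makes the aminomethylene carbon (the future C4) an iminium-type electrophile; C4a of 11, the only carbon of ring A that still bears hydrogen and one activated by the ortho C8a hydroxyl and the para C7 hydroxyl, attacks it in a Friedel–Crafts (Mannich-type) alkenylation. Loss of dimethylamine from the benzylic amine, assisted by the ortho and para hydroxyls, should give the 2-hydroxycinnamate 22, whose C3=C4 bond isomerises through its protonated, quinone methide-like form until the C8a hydroxyl and the ester are cis. Ring B then closes by 6-exo-trig acyl substitution of the C8a hydroxyl at the ester carbon C2 with loss of methanol; this aromatising lactonisation is irreversible and drains reversible side equilibria such as O-vinylation of a phenol or addition at C2′. The closest known reaction type is the acid-mediated Pechmann-type condensation of resorcinols and naphthols with 2-substituted 3-(dimethylamino)acrylates, which gives 3-substituted coumarins without a substituent at C4. No stereocentre is formed; the S carbinol and C6′ (R) are spectators, and the acid medium does not deprotonate C5′, so ring C should not open. The step needs site selectivity, which is built in because C4a is the only free position and only the C8a hydroxyl is next to it. It also needs chemoselectivity against capture of the electrophile by the side-chain oxygen (isochroman formation), which the silyl ether and the anhydrous, moderately acidic conditions are meant to secure.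

Step 13
Reactants: 23 7-hydroxy-6,8-dimethyl-3-[(R)-6-methyl-4-oxo-5,6-dihydro-4H-pyran-2-yl]-5-[(S)-2-(triisopropylsilyloxy)propyl]-2H-chromen-2-one
Product: 24 7-hydroxy-5-[(S)-2-hydroxypropyl]-6,8-dimethyl-3-[(R)-6-methyl-4-oxo-5,6-dihydro-4H-pyran-2-yl]-2H-chromen-2-one
Conditions: HF·pyridine, pyridine, THF, 0 °C → rt
Reagents that add atoms: none
Why: Fluoride-mediated cleavage of the silyl ether, driven by Si–F bond formation; the buffered, weakly acidic medium avoids the base-induced opening of ring C and of the lactone, and neither stereocentre is touched.

## Compound list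

1 | 5-bromobenzene-1,3-diol | Oc1cc(Br)cc(O)c1 | starting material
2 | 1-bromo-3,5-bis(methoxymethoxy)benzene | COCOc1cc(Br)cc(OCOC)c1 | intermediate
3 | (S)-propylene oxide | C[C@H]1CO1 | starting material
4 | [3,5-bis(methoxymethoxy)phenyl]magnesium bromide | COCOc1cc([Mg]Br)cc(OCOC)c1 | intermediate (not isolated)
5 | (S)-1-[3,5-bis(methoxymethoxy)phenyl]propan-2-ol | COCOc1cc(C[C@H](C)O)cc(OCOC)c1 | intermediate
6 | {[(S)-1-[3,5-bis(methoxymethoxy)phenyl]propan-2-yl]oxy}triisopropylsilane | COCOc1cc(C[C@H](C)O[Si](C(C)C)(C(C)C)C(C)C)cc(OCOC)c1 | intermediate
7 | {2,6-bis(methoxymethoxy)-4-[(S)-2-(triisopropylsilyloxy)propyl]phenyl}lithium | [Li]c1c(OCOC)cc(C[C@H](C)O[Si](C(C)C)(C(C)C)C(C)C)cc1OCOC | intermediate (not isolated)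
8 | {[(S)-1-[3,5-bis(methoxymethoxy)-4-methylphenyl]propan-2-yl]oxy}triisopropylsilane | Cc1c(OCOC)cc(C[C@H](C)O[Si](C(C)C)(C(C)C)C(C)C)cc1OCOC | intermediate
9 | {2,4-bis(methoxymethoxy)-3-methyl-6-[(S)-2-(triisopropylsilyloxy)propyl]phenyl}lithium | [Li]c1c(OCOC)c(C)c(OCOC)cc1C[C@H](C)O[Si](C(C)C)(C(C)C)C(C)C | intermediate (not isolated)
10 | {[(S)-1-[3,5-bis(methoxymethoxy)-2,4-dimethylphenyl]propan-2-yl]oxy}triisopropylsilane | Cc1c(OCOC)c(C)c(OCOC)cc1C[C@H](C)O[Si](C(C)C)(C(C)C)C(C)C | intermediate
11 | 2,4-dimethyl-5-[(S)-2-(triisopropylsilyloxy)propyl]benzene-1,3-diol | Cc1c(O)c(C)c(O)cc1C[C@H](C)O[Si](C(C)C)(C(C)C)C(C)C | intermediate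
12 | methyl (R)-3-hydroxybutanoate | C[C@@H](O)CC(=O)OC | starting material
13 | methyl (R)-3-(tert-butyldimethylsilyloxy)butanoate | C[C@@H](O[Si](C)(C)C(C)(C)C)CC(=O)OC | intermediate
14 | (R)-3-(tert-butyldimethylsilyloxy)-N-methoxy-N-methylbutanamide | C[C@@H](O[Si](C)(C)C(C)(C)C)CC(=O)N(C)OC | intermediate
15 | methyl acetoacetate | COC(=O)CC(C)=O | starting material
16 | sodium lithium dienolate (dianion) of methyl acetoacetate | [Na+].[Li+].C=C([O-])C=C([O-])OC | intermediate (not isolated)
17 | methyl (R)-7-(tert-butyldimethylsilyloxy)-3,5-dioxooctanoate | C[C@@H](O[Si](C)(C)C(C)(C)C)CC(=O)CC(=O)CC(=O)OC | intermediate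
18 | methyl (R)-7-hydroxy-3,5-dioxooctanoate | C[C@@H](O)CC(=O)CC(=O)CC(=O)OC | intermediate (not isolated)
19 | methyl 2-[(6R)-2-hydroxy-6-methyl-4-oxotetrahydro-2H-pyran-2-yl]acetate (both epimers at the hemiketal carbon) | COC(=O)CC1(O)CC(=O)C[C@@H](C)O1 | intermediate (not isolated)
20 | methyl 2-[(R)-6-methyl-4-oxo-5,6-dihydro-4H-pyran-2-yl]acetate | COC(=O)CC1=CC(=O)C[C@@H](C)O1 | intermediate
21 | methyl (E)-3-(dimethylamino)-2-[(R)-6-methyl-4-oxo-5,6-dihydro-4H-pyran-2-yl]acrylate | CN(C)/C=C(/C(=O)OC)C1=CC(=O)C[C@@H](C)O1 | intermediate
22 | methyl (Z)-3-{2,4-dihydroxy-3,5-dimethyl-6-[(S)-2-(triisopropylsilyloxy)propyl]phenyl}-2-[(R)-6-methyl-4-oxo-5,6-dihydro-4H-pyran-2-yl]acrylate | COC(=O)/C(=C\c1c(O)c(C)c(O)c(C)c1C[C@H](C)O[Si](C(C)C)(C(C)C)C(C)C)C1=CC(=O)C[C@@H](C)O1 | intermediate (not isolated)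
23 | 7-hydroxy-6,8-dimethyl-3-[(R)-6-methyl-4-oxo-5,6-dihydro-4H-pyran-2-yl]-5-[(S)-2-(triisopropylsilyloxy)propyl]-2H-chromen-2-one | Cc1c(O)c(C)c2oc(=O)c(C3=CC(=O)C[C@@H](C)O3)cc2c1C[C@H](C)O[Si](C(C)C)(C(C)C)C(C)C | intermediate
24 | 7-hydroxy-5-[(S)-2-hydroxypropyl]-6,8-dimethyl-3-[(R)-6-methyl-4-oxo-5,6-dihydro-4H-pyran-2-yl]-2H-chromen-2-one | Cc1c(O)c(C)c2oc(=O)c(C3=CC(=O)C[C@@H](C)O3)cc2c1C[C@H](C)O | target

## Step count and least certain steps

Total step count: 13. Longest linear sequence: 8 steps (steps 1 to 6, 12 and 13). The ring C branch (steps 7 to 11) joins at step 12.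

**Step 12 (key step).** The most likely failure is acid-induced loss of the silyl ether before the C4–C4a bond has formed. The freed carbinol would then capture the iminium carbon and divert the sequence into an oxa-Pictet–Spengler cyclisation. A second risk is slow attack at C4a, which is flanked by the side chain, leaving ring C exposed to hot acid for a long time. The fallback sets out from 11. Magnesium-mediated ortho-formylation (MgCl2, Et3N, paraformaldehyde, MeCN, reflux) at the only free position would give 2,4-dihydroxy-3,5-dimethyl-6-[(S)-2-(triisopropylsilyloxy)propyl]benzaldehyde F1. Knoevenagel condensation of F1 with the ester 20 (piperidinium acetate, EtOH, 60 °C), followed by spontaneous lactonisation, would return to the route at 23. This detour closes ring B at C3–C4 in a weakly buffered medium and also does without the enamino ester 21, should step 11 not deliver it cleanly.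

**Step 5.** Deprotonation may occur at the benzylic methyl between the two acetal oxygens instead of on the ring, or ring metalation may stay incomplete because the site is crowded, giving mixtures after methylation. The fallback sets out from 8. Electrophilic bromination (NBS, MeCN, 0 °C) at one of the two equivalent activated positions would give {[(S)-1-[2-bromo-3,5-bis(methoxymethoxy)-4-methylphenyl]propan-2-yl]oxy}triisopropylsilane F2. Bromine–lithium exchange (t-BuLi, THF, −78 °C) and quenching with iodomethane would return to the route at 10.

**Step 9.** Proton transfer from the acidic product to the dianion may stall the acylation, and enolisation of 14 followed by β-elimination of the silanolate may consume the amide. The fallback sets out from 13. Reduction with i-Bu2AlH (CH2Cl2, −78 °C) would give (R)-3-(tert-butyldimethylsilyloxy)butanal F3. Aldol addition of the dianion 16 to F3 (THF, −78 °C) would give methyl (7R)-7-(tert-butyldimethylsilyloxy)-5-hydroxy-3-oxooctanoate F4 as a mixture of C5 epimers, and oxidation with Dess–Martin periodinane would return to the route at 17.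

**Step 6.** The Lewis acid may partly remove the silyl ether, or the cation released from the acetal may alkylate the freed, very electron-rich resorcinol at its one open position. The fallback sets out from 10. Global acidic methanolysis (HCl, MeOH, 50 °C), in which the solvent traps the methoxymethyl cation, would give 5-[(S)-2-hydroxypropyl]-2,4-dimethylbenzene-1,3-diol F5. Exhaustive silylation (TIPSOTf, 2,6-lutidine, CH2Cl2) would give triisopropyl{[(S)-1-{2,4-dimethyl-3,5-bis[(triisopropylsilyl)oxy]phenyl}propan-2-yl]oxy}silane F6. Selective cleavage of the two aryl silyl ethers (KHF2, MeOH, rt), which react far faster than the alkyl silyl ether, would return to the route at 11.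

## Further compounds

F1 | step 12 | 2,4-dihydroxy-3,5-dimethyl-6-[(S)-2-(triisopropylsilyloxy)propyl]benzaldehyde | Cc1c(O)c(C)c(O)c(C=O)c1C[C@H](C)O[Si](C(C)C)(C(C)C)C(C)C
F2 | step 5 | {[(S)-1-[2-bromo-3,5-bis(methoxymethoxy)-4-methylphenyl]propan-2-yl]oxy}triisopropylsilane | Brc1c(OCOC)c(C)c(OCOC)cc1C[C@H](C)O[Si](C(C)C)(C(C)C)C(C)C
F3 | step 9 | (R)-3-(tert-butyldimethylsilyloxy)butanal | C[C@@H](O[Si](C)(C)C(C)(C)C)CC=O
F4 | step 9 | methyl (7R)-7-(tert-butyldimethylsilyloxy)-5-hydroxy-3-oxooctanoate (both C5 epimers) | C[C@@H](O[Si](C)(C)C(C)(C)C)CC(O)CC(=O)CC(=O)OC
F5 | step 6 | 5-[(S)-2-hydroxypropyl]-2,4-dimethylbenzene-1,3-diol | Cc1c(O)c(C)c(O)cc1C[C@H](C)O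
F6 | step 6 | triisopropyl{[(S)-1-{2,4-dimethyl-3,5-bis[(triisopropylsilyl)oxy]phenyl}propan-2-yl]oxy}silane | Cc1c(O[Si](C(C)C)(C(C)C)C(C)C)c(C)c(O[Si](C(C)C)(C(C)C)C(C)C)cc1C[C@H](C)O[Si](C(C)C)(C(C)C)C(C)C
A1 | alternative 1 | 1-methoxy-2-methyl-1,3-bis(trimethylsilyloxy)penta-1,3-diene (geometry as obtained on silylation) | COC(O[Si](C)(C)C)=C(C)C(O[Si](C)(C)C)=CC
A2 | alternative 1 | methyl (S)-5-(tert-butyldimethylsilyloxy)hex-2-ynoate | COC(=O)C#CC[C@H](C)O[Si](C)(C)C(C)(C)C
A3 | alternative 1 | methyl 2,4-dihydroxy-3,5-dimethyl-6-[(S)-2-(tert-butyldimethylsilyloxy)propyl]benzoate | COC(=O)c1c(O)c(C)c(O)c(C)c1C[C@H](C)O[Si](C)(C)C(C)(C)C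
A4 | alternative 2 | 3-[(S)-2-(tert-butyldimethylsilyloxy)propyl]-2-methylcyclobut-2-en-1-one | CC1=C(C[C@H](C)O[Si](C)(C)C(C)(C)C)CC1=O
A5 | alternative 2 | triisopropyl(prop-1-yn-1-yloxy)silane | CC#CO[Si](C(C)C)(C(C)C)C(C)C
A6 | alternative 2 | 2,4-dimethyl-5-[(S)-2-(tert-butyldimethylsilyloxy)propyl]-3-(triisopropylsilyloxy)phenol | Cc1c(O[Si](C(C)C)(C(C)C)C(C)C)c(C)c(O)cc1C[C@H](C)O[Si](C)(C)C(C)(C)C
A7 | alternative 3 | (2R)-6-[(E)-2-{4-(tert-butyldimethylsilyloxy)-2-hydroxy-3,5-dimethyl-6-[(S)-2-(tert-butyldimethylsilyloxy)propyl]phenyl}ethenyl]-2-methyl-2,3-dihydro-4H-pyran-4-one | Cc1c(O[Si](C)(C)C(C)(C)C)c(C)c(O)c(/C=C/C2=CC(=O)C[C@@H](C)O2)c1C[C@H](C)O[Si](C)(C)C(C)(C)C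
A8 | alternative 3 | 7-(tert-butyldimethylsilyloxy)-5-[(S)-2-(tert-butyldimethylsilyloxy)propyl]-6,8-dimethyl-3-[(R)-6-methyl-4-oxo-5,6-dihydro-4H-pyran-2-yl]-2H-chromen-2-one | Cc1c(O[Si](C)(C)C(C)(C)C)c(C)c2oc(=O)c(C3=CC(=O)C[C@@H](C)O3)cc2c1C[C@H](C)O[Si](C)(C)C(C)(C)C
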